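**Plan**
- Retrosynthesis: first the two angelate C–O bonds; then the cyclobutane bond C4–C10, formed from a C4 enolate whose one-carbon handle is later excised; then C2–C3 and C4–C5 of the cyclohexanone ring in one [4+2] event; then C1–C11, back to a cycloheptadienone.
- Forward: the seven-membered ring comes from carvone (as eucarvone, which already carries the three ring methyls), the six-membered ring from the key cycloaddition, the four-membered ring last by intramolecular epoxide alkylation.
- Enabling feature: in the ring C11–C1(=O)–C2–C3–C4–C5, C2 is α and C5 (through C11) is β to the C1 carbonyl, so the ring is a 2-oxido-diene C2=C1(O⁻)–C11=C5 plus the ene C3=C4. The 7-oxygen lies on the face of the seven-membered ring where C4 sits, two ring atoms from C5, so it can carry the ene as a crotonate (temporary δ-lactone).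
- Stereochemistry: the Jacobsen–Katsuki epoxidation sets C7/C8; the O7 tether sets C5, C4 and C3; enolate protonation sets C11; hydroxyl-directed epoxidation and anti opening set C9 and C10.

Key step: step 8

Remark: carbon numbers in names follow the longipinane skeleton (C1 ketone, C2 CH2, C3 CHMe, C4 and C11 the cyclobutane CH groups in the six-membered ring, C5 and C10 the other cyclobutane carbons, C6 CMe2, C7–C9 oxygenated). α marks the face of the seven-membered ring turned to C11/C1 (8-O, 9-O), β the face turned to C4 (7-O). Both acyl groups are angelates, (Z)-2-methylbut-2-enoates.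

**Step 1**
Reactants: 1 (R)-(−)-carvone
Product: 4 eucarvone, via carvone hydrobromide 2 (not isolated), via car-3-en-2-one 3 (not isolated)
Conditions: HBr (33% in AcOH), 0 °C; evaporate; KOH, MeOH, reflux
Reagents that add atoms: none
Why: Markovnikov hydrobromination of the isopropenyl group, 3-exo alkylation of the α'-enolate to the carenone and its base-mediated cyclopropane opening (carvone-to-eucarvone rearrangement) should give the achiral cycloheptadienone; the carvone stereocentre is lost.

**Step 2**
Reactants: 4 eucarvone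
Product: 5 (1R,7S)-3,6,6-trimethyl-8-oxabicyclo[5.1.0]oct-2-en-4-one
Conditions: (R,R)-[Mn(salen)Cl] (5 mol %; salen = N,N'-bis(3,5-di-tert-butylsalicylidene)cyclohexane-1,2-diamine dianion), NaOCl (aq., pH 11), 4-phenylpyridine N-oxide, CH2Cl2, 0 °C
Reagents that add atoms: sodium hypochlorite, [Na+].[O-]Cl
Why: Jacobsen–Katsuki epoxidation should take the cis-disubstituted, conjugated distal alkene (the enone alkene is trisubstituted and electron-poor); the facial sense is assigned by analogy with conjugated cis-alkenes flanked by a quaternary carbon (2,2-dimethylchromene) and is to be confirmed on the first run, since it fixes the absolute configuration of the whole route.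

**Step 3**
Reactants: 5 epoxy enone
Product: 6 (4S,5S)-4,5-dihydroxy-2,6,6-trimethylcyclohept-2-en-1-one
Conditions: HClO4 (cat.), THF–H2O, 0 °C
Reagents that add atoms: water, O
Why: Acid-catalysed hydrolysis of the vinyl epoxide by SN2-type attack of water at the allylic carbon C8 with inversion (C7 is neopentyl) should give the trans-7,8-diol.

**Step 4**
Reactants: 6 trans-diol
Product: 8 (4S,5S)-2,6,6-trimethyl-4-(triethylsilyloxy)-5-(trimethylsilyloxy)cyclohept-2-en-1-one, via 8-O-triethylsilyl diol 7 (not isolated)
Conditions: TESCl (1.05 equiv), imidazole, CH2Cl2, −40 °C; then TMSCl (1.5 equiv), 0 °C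
Reagents that add atoms: chlorotriethylsilane, CC[Si](Cl)(CC)CC; chlorotrimethylsilane, C[Si](C)(C)Cl
Why: Silyl ether formation: the allylic 8-OH reacts first with TESCl, and the hindered 7-OH next to the quaternary carbon is then capped in the same flask with the small, acid-labile TMS group.

**Step 5**
Reactants: 8 bis-silyl enone
Product: 10 (4S,5S)-3,3,7-trimethyl-5-(triethylsilyloxy)-4-(trimethylsilyloxy)cyclohepta-1,6-dien-1-yl trifluoromethanesulfonate, via potassium dienolate 9 (not isolated)
Conditions: KN(SiMe3)2 (1.1 equiv), THF, −78 °C; 2-[N,N-bis(trifluoromethylsulfonyl)amino]-5-chloropyridine, −78 °C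
Reagents that add atoms: 2-[N,N-bis(trifluoromethylsulfonyl)amino]-5-chloropyridine, O=S(=O)(N(c1ccc(Cl)cn1)S(=O)(=O)C(F)(F)F)C(F)(F)F
Why: Kinetic α'-deprotonation at the only enolisable CH2 (C5) gives the cross-conjugated enolate, which is trapped on oxygen (enol triflate formation); no ester is present at this stage.

**Step 6**
Reactants: 10 dienyl triflate, 11 tributyl(1-ethoxyvinyl)stannane
Product: 13 1-[(4S,5S)-4-hydroxy-3,3,7-trimethyl-5-(triethylsilyloxy)cyclohepta-1,6-dien-1-yl]ethan-1-one, via 2-ethoxydiene 12 (not isolated)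
Conditions: Pd(PPh3)4 (5 mol %), LiCl (3 equiv), THF, 60 °C; then 5% aq. oxalic acid, THF, 0 °C
Reagents that add atoms: tributyl(1-ethoxyvinyl)stannane, CCCC[Sn](CCCC)(CCCC)C(=C)OCC; water, O
Why: Stille coupling attaches C1 and C2 to C11; mild acid should then hydrolyse the 2-ethoxydiene to the methyl ketone and cleave the TMS ether while the bulkier TES ether stays.

**Step 7**
Reactants: 13 hydroxy dienone, 14 crotonic anhydride
Product: 15 (1S,7S)-4-acetyl-2,2,5-trimethyl-7-(triethylsilyloxy)cyclohepta-3,5-dien-1-yl (2E)-but-2-enoate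
Conditions: DMAP (0.3 equiv), Et3N, CH2Cl2, 0→25 °C
Reagents that add atoms: (2E)-but-2-enoic anhydride, C/C=C/C(=O)OC(=O)/C=C/C
Why: DMAP-catalysed acylation (Steglich-type acyl transfer) of the free 7-OH installs the E-crotonate that serves as the tethered two-carbon partner.

**Step 8**
Reactants: 15 acetyl-diene crotonate
Product: 18 keto δ-lactone (8-OTES), via lithium 2-oxidodiene 16 (not isolated), via cycloadduct lithium enolate 17 (not isolated)
Conditions: LiN(SiMe3)2 (1.1 equiv), THF, −78→−30 °C; AcOH, −78 °C
Reagents that add atoms: none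
Why: LiN(SiMe3)2 removes a proton from the acetyl methyl (more acidic than the crotonate γ-H) to give the 2-oxido-diene C2=C1(OLi)–C11=C5, which adds to the tethered crotonate so that C2 bonds to the β-carbon (C3) and the α-carbon (C4) bonds to C5; this is an anion-accelerated intramolecular Diels–Alder reaction, in its stepwise limit the intramolecular double Michael reaction of an enone dienolate on a tethered enoate, which is the closest known reaction type. The cyclohexanone ring is closed by the [4+2] event, and the C4–C5 bond closes the temporary δ-lactone at the same time (6-exo-trig in the Michael description). C5 and C4 are controlled by the tether: the crotonate hangs from O7 two ring atoms from C5, so it can reach C5 only on the O7 face and only with its carbonyl under the diene (endo, cis-fused lactone). C3 is controlled by the E geometry of the crotonate, which places the methyl trans to the carbonyl on C4 and hence on the ring face opposite to C6. C11 is set when acetic acid protonates the extended enolate at its α-carbon from the convex face, cis to H-5, which gives the β,γ-unsaturated ketone. Regioselectivity follows from polarity matching (nucleophilic C2 on electrophilic C3) and from the tether, and the low temperature avoids the [1,5]-hydrogen shift of the cycloheptadiene and loss of the 8-silyloxy group from enolate 17.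

**Step 9**
Reactants: 18 keto δ-lactone (8-OTES)
Product: 19 keto δ-lactone (8-OH)
Conditions: HF·pyridine, pyridine, THF, 0 °C
Reagents that add atoms: none
Why: Buffered fluoride desilylation should free the allylic 8-OH without touching the lactone or the β,γ-unsaturated ketone.

**Step 10**
Reactants: 19 allylic alcohol
Product: 20 9α,10α-epoxy alcohol
Conditions: VO(acac)2 (5 mol %), t-BuOOH, CH2Cl2, 0→25 °C
Reagents that add atoms: tert-butyl hydroperoxide, CC(C)(C)OO
Why: Hydroxyl-directed epoxidation of a cyclic allylic alcohol (vanadium-catalysed) delivers oxygen syn to the 8-OH, which sets C9 and puts the epoxide oxygen at C10 opposite to the face from which C4 must arrive.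

**Step 11**
Reactants: 20 epoxy alcohol
Product: 21 epoxy keto lactone (8-OTBS)
Conditions: TBSCl, imidazole, DMAP (cat.), DMF, 40 °C
Reagents that add atoms: tert-butylchlorodimethylsilane, CC(C)(C)[Si](C)(C)Cl
Why: Silyl ether formation under weakly basic conditions gives the 8-O protecting group that is kept until the last step.

**Step 12**
Reactants: 21 epoxy keto lactone (8-OTBS)
Product: 23 cyclobutane lactone (9-OH), via bis-enolate 22 (not isolated)
Conditions: LiN(iPr)2 (2.3 equiv), THF, −78 °C; Et2AlCl (2.3 equiv), −78→0 °C; aq. potassium sodium tartrate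
Reagents that add atoms: none
Why: Proposed new method: the ketone is held as its kinetic C2 enolate (so C11–H is not removed) and the lactone is deprotonated at C4; the cis ring fusion holds the C4 enolate carbon about 3 Å behind C10 on the axis of the C10–O bond, whose oxygen is bound to aluminium, so a 4-exo-tet opening with inversion at the tertiary carbon C10 should close the cyclobutane, make C10 quaternary and leave the 9-oxygen α; attack at C9 is geometrically impossible, and the step is irreversible because epoxide strain is released as cyclobutane strain is built. The closest known reaction types are the epoxynitrile cyclization (4-exo epoxide opening by a stabilised carbanion to give cyclobutanes) and the opening of epoxides by aluminium ester enolates; new are the lactone enolate as nucleophile and the bond between two fully substituted carbons.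

**Step 13**
Reactants: 23 cyclobutane lactone
Product: 25 7β,9α-dihydroxy-8α-(tert-butyldimethylsilyloxy)longipinan-1-one, via lithium carboxylate 24 (not isolated)
Conditions: LiOH, THF–H2O, 50 °C; evaporate; 9-mesityl-10-phenylacridinium BF4 (5 mol %), (PhS)2 (10 mol %), CF3CH2OH, blue LEDs, 25 °C
Reagents that add atoms: none
Why: Saponification of the strained lactone frees the 7-OH, and photoredox hydrodecarboxylation of the tertiary carboxylate (acridinium photocatalyst, thiol hydrogen-atom transfer) replaces CO2 by H at the bridgehead C4, where no stereochemical choice exists; using the salt directly avoids relactonisation.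

**Step 14**
Reactants: 25 diol, 26 angelic acid
Product: 27 7β,9α-bis(angeloyloxy)-8α-(tert-butyldimethylsilyloxy)longipinan-1-one
Conditions: 26, 2,4,6-trichlorobenzoyl chloride, Et3N, toluene, 25 °C; then 25, DMAP, toluene, 80 °C
Reagents that add atoms: (2Z)-2-methylbut-2-enoic acid, C/C=C(/C)C(=O)O
Why: Yamaguchi esterification through the mixed anhydride should acylate both hindered secondary hydroxyls and is the usual way to keep the Z geometry of angelates.

**Step 15**
Reactants: 27 bis-angelate silyl ether
Product: 28 target, 7β,9α-bis(angeloyloxy)-8α-hydroxylongipinan-1-one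
Conditions: HF·pyridine, THF, 0→25 °C
Reagents that add atoms: none
Why: Fluoride cleavage of the TBS ether under buffered, mildly acidic conditions should free the 8-OH without acyl migration or angelate isomerisation.

**Compound list**
1 | (R)-(−)-carvone, (5R)-2-methyl-5-(prop-1-en-2-yl)cyclohex-2-en-1-one | CC1=CC[C@H](CC1=O)C(C)=C | starting material
2 | carvone hydrobromide, (5R)-5-(2-bromopropan-2-yl)-2-methylcyclohex-2-en-1-one | CC1=CC[C@H](CC1=O)C(C)(C)Br | intermediate
3 | car-3-en-2-one, (1S,6R)-3,7,7-trimethylbicyclo[4.1.0]hept-3-en-2-one | CC1=CC[C@H]2C(C)(C)[C@H]2C1=O | intermediate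
4 | eucarvone, 2,6,6-trimethylcyclohepta-2,4-dien-1-one | CC1=CC=CC(C)(C)CC1=O | intermediate
5 | (1R,7S)-3,6,6-trimethyl-8-oxabicyclo[5.1.0]oct-2-en-4-one | CC1=C[C@H]2O[C@H]2C(C)(C)CC1=O | intermediate
6 | (4S,5S)-4,5-dihydroxy-2,6,6-trimethylcyclohept-2-en-1-one | CC1=C[C@H](O)[C@@H](O)C(C)(C)CC1=O | intermediate
7 | (4S,5S)-5-hydroxy-2,6,6-trimethyl-4-(triethylsilyloxy)cyclohept-2-en-1-one | CC1=C[C@H](O[Si](CC)(CC)CC)[C@@H](O)C(C)(C)CC1=O | intermediate
8 | (4S,5S)-2,6,6-trimethyl-4-(triethylsilyloxy)-5-(trimethylsilyloxy)cyclohept-2-en-1-one | CC1=C[C@H](O[Si](CC)(CC)CC)[C@@H](O[Si](C)(C)C)C(C)(C)CC1=O | intermediate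
9 | potassium (4S,5S)-3,3,7-trimethyl-5-(triethylsilyloxy)-4-(trimethylsilyloxy)cyclohepta-1,6-dien-1-olate | CC1=C[C@H](O[Si](CC)(CC)CC)[C@@H](O[Si](C)(C)C)C(C)(C)C=C1[O-].[K+] | intermediate
10 | (4S,5S)-3,3,7-trimethyl-5-(triethylsilyloxy)-4-(trimethylsilyloxy)cyclohepta-1,6-dien-1-yl trifluoromethanesulfonate | CC1=C[C@H](O[Si](CC)(CC)CC)[C@@H](O[Si](C)(C)C)C(C)(C)C=C1OS(=O)(=O)C(F)(F)F | intermediate
11 | tributyl(1-ethoxyvinyl)stannane | CCCC[Sn](CCCC)(CCCC)C(=C)OCC | starting material
12 | (4S,5S)-1-(1-ethoxyvinyl)-3,3,7-trimethyl-5-(triethylsilyloxy)-4-(trimethylsilyloxy)cyclohepta-1,6-diene | CC1=C[C@H](O[Si](CC)(CC)CC)[C@@H](O[Si](C)(C)C)C(C)(C)C=C1C(=C)OCC | intermediate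
13 | 1-[(4S,5S)-4-hydroxy-3,3,7-trimethyl-5-(triethylsilyloxy)cyclohepta-1,6-dien-1-yl]ethan-1-one | CC1=C[C@H](O[Si](CC)(CC)CC)[C@@H](O)C(C)(C)C=C1C(C)=O | intermediate
14 | crotonic anhydride, (2E)-but-2-enoic anhydride | C/C=C/C(=O)OC(=O)/C=C/C | starting material
15 | (1S,7S)-4-acetyl-2,2,5-trimethyl-7-(triethylsilyloxy)cyclohepta-3,5-dien-1-yl (2E)-but-2-enoate | CC1=C[C@H](O[Si](CC)(CC)CC)[C@@H](OC(=O)/C=C/C)C(C)(C)C=C1C(C)=O | intermediate
16 | lithium enolate of 15 at the acetyl methyl (2-oxido-diene C2=C1(OLi)–C11=C5) | CC1=C[C@H](O[Si](CC)(CC)CC)[C@@H](OC(=O)/C=C/C)C(C)(C)C=C1C(=C)[O-].[Li+] | intermediate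
17 | lithium dienolate of cycloadduct 18 (C1–OLi, C1=C11, C9=C10) | CC[Si](CC)(CC)O[C@H]1C=C(C)C2=C([O-])C[C@@H](C)[C@@H]3C(=O)O[C@H]1C(C)(C)[C@H]23.[Li+] | intermediate
18 | 1-oxo-8α-(triethylsilyloxy)-4,10-seco-longipin-9-ene-4,7-carbolactone (cyclohexanone ring cis-fused at C5–C11 to the cycloheptene; lactone C=O on C4, ring O on C7; 3-Me, H-4, H-5, H-11 on one face, lactone bridge on the other; 3R,4S,5R,7S,8S,11R) | CC[Si](CC)(CC)O[C@H]1C=C(C)[C@@H]2C(=O)C[C@@H](C)[C@@H]3C(=O)O[C@H]1C(C)(C)[C@H]23 | intermediate
19 | 8α-hydroxy-1-oxo-4,10-seco-longipin-9-ene-4,7-carbolactone (18 without the silyl group) | O[C@H]1C=C(C)[C@@H]2C(=O)C[C@@H](C)[C@@H]3C(=O)O[C@H]1C(C)(C)[C@H]23 | intermediate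
20 | 9α,10α-epoxy-8α-hydroxy-1-oxo-4,10-seco-longipinane-4,7-carbolactone (epoxide oxygen cis to the 8-OH) | O[C@H]1[C@H]2O[C@@]2(C)[C@@H]3C(=O)C[C@@H](C)[C@@H]4C(=O)O[C@H]1C(C)(C)[C@H]34 | intermediate
21 | 8-O-tert-butyldimethylsilyl ether of 20 | CC(C)(C)[Si](C)(C)O[C@H]1[C@H]2O[C@@]2(C)[C@@H]3C(=O)C[C@@H](C)[C@@H]4C(=O)O[C@H]1C(C)(C)[C@H]34 | intermediate
22 | dilithium bis-enolate of 21 (ketone enolate C1=C2, lactone enolate at C4; transmetalated to aluminium in the flask) | CC(C)(C)[Si](C)(C)O[C@H]1[C@H]2O[C@@]2(C)[C@@H]3C([O-])=C[C@@H](C)C4=C([O-])O[C@H]1C(C)(C)[C@H]34.[Li+].[Li+] | intermediate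
23 | 8α-(tert-butyldimethylsilyloxy)-9α-hydroxy-1-oxolongipinane-4,7-carbolactone (cyclobutane closed; lactone C=O on C4, ring O on C7; target configuration at C3, C5, C7–C11) | O=C1O[C@@H]2[C@@H](O[Si](C)(C)C(C)(C)C)[C@@H](O)[C@]3(C)[C@@]14[C@@H]([C@H]3C(=O)C[C@H]4C)C2(C)C | intermediate
24 | lithium 8α-(tert-butyldimethylsilyloxy)-7β,9α-dihydroxy-1-oxolongipinane-4-carboxylate | O[C@@H]1[C@@H](O[Si](C)(C)C(C)(C)C)[C@@H](O)[C@]2(C)[C@]3(C([O-])=O)[C@@H]([C@H]2C(=O)C[C@H]3C)C1(C)C.[Li+] | intermediate
25 | 7β,9α-dihydroxy-8α-(tert-butyldimethylsilyloxy)longipinan-1-one | O[C@@H]1[C@@H](O[Si](C)(C)C(C)(C)C)[C@@H](O)[C@]2(C)[C@@H]3[C@@H]([C@H]2C(=O)C[C@H]3C)C1(C)C | intermediate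
26 | angelic acid, (2Z)-2-methylbut-2-enoic acid | C/C=C(/C)C(=O)O | starting material
27 | 7β,9α-bis(angeloyloxy)-8α-(tert-butyldimethylsilyloxy)longipinan-1-one | C/C=C(/C)C(=O)O[C@@H]1[C@@H](O[Si](C)(C)C(C)(C)C)[C@@H](OC(=O)/C(C)=C\C)[C@]2(C)[C@@H]3[C@@H]([C@H]2C(=O)C[C@H]3C)C1(C)C | intermediate
28 | (3R,4S,5S,7S,8R,9S,10R,11R)-7,9-bis[(2Z)-2-methylbut-2-enoyloxy]-8-hydroxylongipinan-1-one | C/C=C(/C)C(=O)O[C@@H]1[C@@H](O)[C@@H](OC(=O)/C(C)=C\C)[C@]2(C)[C@@H]3[C@@H]([C@H]2C(=O)C[C@H]3C)C1(C)C | target

**Totals and risks**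
Total steps: 15. Longest linear sequence: 15 (from carvone).

Steps most likely to fail:

1. Step 12 (Proposed new method). What may go wrong: no C–C bond formation at the tertiary epoxide carbon, with competing enolisation towards C11 and β-elimination of the epoxide, or hydride-shift rearrangement of the aluminium-bound epoxide to a ketone.

2. Step 8 (key step). What may go wrong: slow cycloaddition because the ester tether must adopt its less populated conformer, competing deprotonation of the crotonate, or loss of the 8-silyloxy group from the product dienolate. Fallback, from 13 back to 19: 13 is bis-silylated (TMSOTf, Et3N, −78 °C) to the 2-(trimethylsilyloxy)diene F1 with a 7-O-TMS group. F1 and commercial 3-[(E)-but-2-enoyl]oxazolidin-2-one are joined in an intermolecular, endo-selective Diels–Alder reaction catalysed by [Cu(t-Bu-box)](SbF6)2 (divalent copper; the catalyst enantiomer that reinforces attack on the O7 face), giving the imide cycloadduct F2. HF·pyridine removes the three silyl groups, and the freed 7-OH closes the δ-lactone with loss of oxazolidinone (DMAP if needed), rejoining the route at 19.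

3. Step 14. What may go wrong: incomplete acylation of the two neopentyl-type hydroxyls and Z-to-E isomerisation of the angeloyl group under forcing conditions. Fallback, from 25 back to 27: both hydroxyls are esterified with 2-(diphenoxyphosphoryl)propanoic acid (DCC, DMAP) to the bis(phosphonopropionate) F3, and a Z-selective Horner–Wadsworth–Emmons olefination of both phosphonates with acetaldehyde (KN(SiMe3)2, 18-crown-6, THF, −78 °C) builds the two angelate groups in place, giving 27.

**Further compounds**
F1 | step 8 | 7-O-trimethylsilyl 2-(trimethylsilyloxy)diene from 13 | CC1=C[C@H](O[Si](CC)(CC)CC)[C@@H](O[Si](C)(C)C)C(C)(C)C=C1C(=C)O[Si](C)(C)C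
F2 | step 8 | Diels–Alder adduct: C1 silyl enol ether, C4 N-acyloxazolidinone, 7-OTMS, 8-OTES | CC[Si](CC)(CC)O[C@H]1C=C(C)C2=C(O[Si](C)(C)C)C[C@@H](C)[C@H](C(=O)N3CCOC3=O)[C@@H]2C(C)(C)[C@@H]1O[Si](C)(C)C
F3 | step 14 | 7,9-bis[2-(diphenoxyphosphoryl)propanoate] of 25 (epimers at the phosphonate-bearing carbons) | CC(P(=O)(Oc1ccccc1)Oc1ccccc1)C(=O)O[C@@H]1[C@@H](O[Si](C)(C)C(C)(C)C)[C@@H](OC(=O)C(C)P(=O)(Oc2ccccc2)Oc2ccccc2)[C@]2(C)[C@@H]3[C@@H]([C@H]2C(=O)C[C@H]3C)C1(C)C
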